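The easy step comes first: in the proposed steps the starting material turns by itself into the intermediate, and the two nucleophiles share that intermediate between target and other capture product. In the same proposal the protic impurity diverts starting material to the quenched substrate.

| flask | starting material | first nucleophile | second nucleophile | protic impurity | remark | time |
|---|---|---|---|---|---|---|
| north-west | 2.5 mM | 4 equiv | 0.80 equiv | 5 mM | run made earlier |  |
| south | 10 mM | 4 equiv | 0.80 equiv | 5 mM | run made earlier |  |
| east | 5 mM | 6 equiv | 0.80 equiv | 5 mM | run made earlier |  |
| flask | 5.0 mM | 4.00 equiv | 0.800 equiv | 5.00 mM |  | 25 min |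

| run | time / min | other capture product / % | target / % | starting material / % |
|---|---|---|---|---|
| north-west | 8.00 | 22.6 | 12.9 | 1.5 |
| north-west | 15.0 | 24.9 | 13.1 | 1.1 |
| north-west | 25.0 | 22.5 | 11.3 | 0.2 |
| north-west | 30.0 | 26.3 | 14.1 | 0.9 |
| south | 2.50 | 34.3 | 21.3 | 0.4 |
| south | 6.00 | 34.3 | 21.8 | 0.8 |
| south | 12.0 | 35.6 | 21.1 | 0.4 |
| south | 30.0 | 35.4 | 19.6 | 0.8 |
| east | 4.00 | 23.8 | 18.6 | 0 |
| east | 10.0 | 24.2 | 21.6 | 0 |
| east | 20.0 | 23.9 | 19.6 | 0 |
| east | 30.0 | 24.5 | 18.9 | 0 |

(scatter of a reading: 1 percentage point)

- ratio of other capture product to target at 0.40 s
- ratio of other capture product to target at 20 s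
- ratio of other capture product to target at 25 min

- the analysis behind the earlier runs scatters by 1 percentage point, standard deviation
- steps that have been proposed: starting material -> intermediate; first nucleophile + intermediate -> target; second nucleophile + intermediate -> other capture product; first nucleophile <-> dormant form; starting material + protic impurity -> quenched substrate

The early rungs of the time ladder lie below the first samples. At 2.50 min the south run already shows 0.4 % starting material, and its other capture product changes by 1.1 percentage points up to 30.0 min, against a scatter of 1 point. So the seconds go unread, and the south run shows its other capture product steady to within about that scatter.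

What remains on the last rung is a count. Working with the fraction left and not the fraction made, and averaging the four readings of each run, the north-west, south and east runs give 11.0, 10.7 and 10.8. Their mean, 10.8, is a reading with that scatter in it, a selectivity factor: the logarithm of the fraction of second nucleophile left over the logarithm of the fraction of first nucleophile not turned into target.

The east run has the flask's starting material and protic impurity, and the proposed quench involves neither nucleophile, so this reckoning takes its capture, target plus other capture product, of 43.8 % for the flask. By this reckoning the flask's ratio starts at 2.16, and with average amounts over the run it ends at 1.79. The forecast gives 2.1, 1.9 and 1.8 at 0.40 s, 20 s and 25 min, warning that the “runs do not resolve seconds”.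

The flask gives 1.60, 1.74 and 1.74, so the forecast is high at 0.40 s.

    starting material → intermediate (k = 0.100 s⁻¹)
    first nucleophile + intermediate → target (k = 14000 M⁻¹ s⁻¹)
    second nucleophile + intermediate → other capture product (k = 1.10 × 10⁵ M⁻¹ s⁻¹)
    first nucleophile ⇌ dormant form (K = 0.500, k = 0.170 s⁻¹)
    starting material + protic impurity → quenched substrate (k = 39.0 M⁻¹ s⁻¹)

From the flask's 27.4 % other capture product, the factor 10.8 puts its target at 15.2 %, against 15.8 % found. In the neighbour whose second nucleophile stands at 2.00 equiv, 35.6 % other capture product puts its target at 7.20 %, against 7.51 % found. The forward step to the dormant form, taken alone, has a time of 5.88 s, longer than 0.40 s and shorter than 20 s. Across that span the flask's ratio rises from 1.60 to 1.74.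

The runs stem from a simulated flask on assumed constants, noise included.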